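Both rings of the target are 1,3,5-trisubstituted. In ring A the hydroxyl carbon C5 is meta to C3 (OMe) and C1 (chain), and in ring B the hydroxyl carbon C5' is meta to C3' (O) and C1' (chain). These two C–O bonds are disconnected together. This gives a 1,14-diaryltetradecane with two 1,3-disubstituted rings in which C5–H and C5'–H alone lack an ortho neighbour. One sterically governed iridium-catalysed double C–H borylation, oxidized in the same flask, installs both oxygens. The precursor carries the methyl ether on ring A and a bulky triisopropylsilyl ether on ring B, since a small O-boronate mask can draw the catalyst ortho.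

Key step: step 4

Assumption: ring A is the methoxy ring (C1 chain, C3 OMe, C5 new OH) and ring B is the other ring (C1' chain, C3' silyloxy, C5' new OH). Compounds 1, 2 and 5 are taken as catalogue chemicals. The target has no stereocentre.

Step 1
Reactants: 1 11-bromoundec-1-ene; 2 1-(3-bromopropyl)-3-methoxybenzene
Product: 4 1-methoxy-3-(tetradec-13-en-1-yl)benzene, via undec-10-enylmagnesium bromide 3 (not isolated)
Conditions: 1, Mg, THF, 45 °C; then 2, Li2CuCl4 (3 mol %), NMP, THF, 0 °C to rt
Reagents that add atoms: magnesium, [Mg] (held only in intermediate 3)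
Why: Copper-catalysed Grignard–alkyl bromide cross-coupling (Kochi–Tamura type) joins two unhindered primary carbons (11 + 3 = 14 chain carbons), and neither the terminal alkene nor the aryl methyl ether reacts with the organomagnesium or organocopper species.

Step 2
Reactants: 5 3-bromophenol
Product: 6 (3-bromophenoxy)triisopropylsilane
Conditions: TIPSCl, imidazole, DMF, rt
Reagents that add atoms: chlorotriisopropylsilane, CC(C)[Si](Cl)(C(C)C)C(C)C
Why: Imidazole-promoted O-silylation of a phenol leaves the aryl bromide untouched and installs a group bulky enough to survive the aqueous base of step 3 and to shield both of its ortho positions in step 4.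

Step 3
Reactants: 4 1-methoxy-3-(tetradec-13-en-1-yl)benzene; 6 (3-bromophenoxy)triisopropylsilane
Product: 8 triisopropyl{3-[14-(3-methoxyphenyl)tetradecyl]phenoxy}silane (the O-TIPS ether of 3-[14-(3-methoxyphenyl)tetradecyl]phenol), via B-alkyl-9-BBN adduct 7 (not isolated)
Conditions: 4, 9-BBN, THF, 0 °C to rt; then 6, PdCl2(dppf) (3 mol %), aq K3PO4, THF/DMF, 60 °C
Reagents that add atoms: 9-borabicyclo[3.3.1]nonane, B1C2CCCC1CCC2 (held only in intermediate 7)
Why: Anti-Markovnikov hydroboration of the terminal alkene followed by B-alkyl Suzuki–Miyaura coupling forms the aryl–CH2 bond, the wide-bite-angle dppf ligand favouring reductive elimination over β-hydride elimination and the phosphate base sparing the TIPS ether.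

Step 4
Reactants: 8 triisopropyl{3-[14-(3-methoxyphenyl)tetradecyl]phenoxy}silane
Product: 10 3-[14-(3-hydroxy-5-methoxyphenyl)tetradecyl]-5-[(triisopropylsilyl)oxy]phenol, via C5/C5' bis(pinacol boronate) 9 (not isolated)
Conditions: [Ir(OMe)(cod)]2 (3 mol %), 4,4'-di-tert-butyl-2,2'-bipyridine (dtbpy, 6 mol %), B2pin2 (2.2 equiv), THF, 80 °C; evaporate; then KHSO5 (as 2KHSO5·KHSO4·K2SO4, 2.5 equiv), acetone/THF/H2O, rt, 10 min; aq NaHSO3
Reagents that add atoms: potassium peroxymonosulfate, [K+].[O-]S(=O)(=O)OO (both new oxygen atoms); bis(pinacolato)diboron, CC1(C)OB(OC1(C)C)B1OC(C)(C)C(C)(C)O1 (held only in intermediate 9)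
Why: [Ir(OMe)(cod)]2, dtbpy and B2pin2 generate the tris(boryl) complex of trivalent iridium, which cleaves an aromatic C–H bond by oxidative addition to a pentavalent aryl hydride, releases the aryl boronate by C–B reductive elimination and is restored by B2pin2 with loss of HBpin; peroxymonosulfate then adds to each boron, the aryl group migrates from boron to oxygen at the same carbon and water frees the phenol. The closest known reaction type is the one-pot iridium-catalysed C–H borylation/oxidation that turns 1,3-disubstituted arenes into 3,5-disubstituted phenols, run here on two remote and electronically independent rings of one molecule. No ring is closed and no stereocentre is created. The selectivity needed is site selectivity among eight aromatic C–H bonds, and it is steric: C2 and C2' sit between two substituents, C4 and C4' are ortho to OMe or OTIPS, C6 and C6' are ortho to the chain, so only C5 and C5' admit the crowded catalyst. The TIPS ether shields C2' and C4' and lacks the Lewis-acidic boron of an O-boryl mask that can hold the bipyridine ligand near an ortho C–H, and after the two borylations no unhindered C–H is left, so surplus B2pin2 cannot over-borylate. Benzylic, chain, methoxy and isopropyl C(sp3)–H bonds are far slower under these arene conditions, and the brief, mildly acidic oxidation leaves the aryl TIPS ether and the methyl ether alone.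

Step 5
Reactants: 10 3-[14-(3-hydroxy-5-methoxyphenyl)tetradecyl]-5-[(triisopropylsilyl)oxy]phenol
Product: 11 5-[14-(3-hydroxy-5-methoxyphenyl)tetradecyl]benzene-1,3-diol (target)
Conditions: TBAF (1.5 equiv), AcOH (1.5 equiv), THF, 0 °C to rt
Reagents that add atoms: none
Why: Fluoride-driven cleavage of an aryl silyl ether is fast because of the strong Si–F bond and the good phenoxide leaving group, the acetic acid buffer keeps air-sensitive resorcinolate from building up, and the methyl ether is inert.

Compound list
1 | 11-bromoundec-1-ene | C=CCCCCCCCCCBr | starting material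
2 | 1-(3-bromopropyl)-3-methoxybenzene | COc1cccc(CCCBr)c1 | starting material
3 | undec-10-enylmagnesium bromide | C=CCCCCCCCCC[Mg]Br | intermediate
4 | 1-methoxy-3-(tetradec-13-en-1-yl)benzene | COc1cccc(CCCCCCCCCCCCC=C)c1 | intermediate
5 | 3-bromophenol | Oc1cccc(Br)c1 | starting material
6 | (3-bromophenoxy)triisopropylsilane | CC(C)[Si](Oc1cccc(Br)c1)(C(C)C)C(C)C | intermediate
7 | 9-[14-(3-methoxyphenyl)tetradecyl]-9-borabicyclo[3.3.1]nonane | COc1cccc(CCCCCCCCCCCCCCB2C3CCCC2CCC3)c1 | intermediate
8 | triisopropyl{3-[14-(3-methoxyphenyl)tetradecyl]phenoxy}silane | COc1cccc(CCCCCCCCCCCCCCc2cccc(O[Si](C(C)C)(C(C)C)C(C)C)c2)c1 | intermediate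
9 | triisopropyl{3-[14-(3-methoxy-5-(4,4,5,5-tetramethyl-1,3,2-dioxaborolan-2-yl)phenyl)tetradecyl]-5-(4,4,5,5-tetramethyl-1,3,2-dioxaborolan-2-yl)phenoxy}silane | COc1cc(B2OC(C)(C)C(C)(C)O2)cc(CCCCCCCCCCCCCCc3cc(O[Si](C(C)C)(C(C)C)C(C)C)cc(B4OC(C)(C)C(C)(C)O4)c3)c1 | intermediate
10 | 3-[14-(3-hydroxy-5-methoxyphenyl)tetradecyl]-5-[(triisopropylsilyl)oxy]phenol | COc1cc(O)cc(CCCCCCCCCCCCCCc2cc(O)cc(O[Si](C(C)C)(C(C)C)C(C)C)c2)c1 | intermediate
11 | 5-[14-(3-hydroxy-5-methoxyphenyl)tetradecyl]benzene-1,3-diol | COc1cc(O)cc(CCCCCCCCCCCCCCc2cc(O)cc(O)c2)c1 | target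

Total step count: 5. Longest linear sequence: 4 steps (1, 3, 4, 5).

Steps most likely to fail

Step 4.
- Borylation of these electron-rich rings may stall after one ring.
- Site selectivity may erode next to the small methoxy group.
- The peroxymonosulfate may over-oxidize the electron-rich phenols as they form.
- The fallback sets out from 8 and replaces boron by silicon. Sterically controlled C–H silylation uses HSiMe(OSiMe3)2, [Ir(OMe)(cod)]2, 2,4,7-trimethyl-1,10-phenanthroline and cyclohexene as hydrogen acceptor in THF at 100 °C. The larger silyl group discriminates even more strongly against ortho positions, so this should give the C5/C5' bis(heptamethyltrisiloxan-3-yl) derivative of 8 F1.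
- Tamao–Fleming oxidation (H2O2, KHCO3, TBAF, THF/MeOH, rt) converts both C–Si bonds into C–OH. With enough fluoride it also strips the TIPS ether, so the fallback rejoins the route at 11.

Step 3.
- β-Hydride elimination or protodeboronation of the alkylborane may compete.
- Oxidative addition may be slow.
- The silyl ether may be partly lost in hot aqueous base.
- The fallback sets out from 4 and 6 and forms the link by olefin metathesis. Stille vinylation of 6 (tributyl(vinyl)stannane, Pd(PPh3)4, toluene, 100 °C, base-free) gives triisopropyl(3-vinylphenoxy)silane F2.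
- Cross-metathesis of 4 with excess F2 (second-generation Hoveyda–Grubbs catalyst, CH2Cl2, 40 °C) loses ethene and keeps the count of 14 chain carbons. It gives (E)-triisopropyl{3-[14-(3-methoxyphenyl)tetradec-1-en-1-yl]phenoxy}silane F3.
- Hydrogenation (H2, Pd/C, EtOAc, rt) rejoins the route at 8.

Step 1.
- Wurtz-type homocoupling may occur during Grignard formation.
- Reduction or elimination of the bromide in the copper cycle may cut into the cross-coupling.
- The fallback sets out from 1 and uses an organoborane nucleophile under palladium catalysis. Commercial 1-allyl-3-methoxybenzene (C=CCc1cccc(OC)c1) is hydroborated with exactly one equivalent of 9-BBN in THF to give 9-[3-(3-methoxyphenyl)propyl]-9-borabicyclo[3.3.1]nonane F4.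
- F4 is coupled with 1 by alkyl–alkyl Suzuki–Miyaura reaction (Pd(OAc)2, PCy3, K3PO4·H2O, THF, rt). These conditions tolerate the terminal alkene, and the fallback rejoins the route at 4.

Further compounds
F1 | step 4 | triisopropyl{3-(1,1,1,3,5,5,5-heptamethyltrisiloxan-3-yl)-5-[14-(3-(1,1,1,3,5,5,5-heptamethyltrisiloxan-3-yl)-5-methoxyphenyl)tetradecyl]phenoxy}silane | COc1cc([Si](C)(O[Si](C)(C)C)O[Si](C)(C)C)cc(CCCCCCCCCCCCCCc2cc(O[Si](C(C)C)(C(C)C)C(C)C)cc([Si](C)(O[Si](C)(C)C)O[Si](C)(C)C)c2)c1
F2 | step 3 | triisopropyl(3-vinylphenoxy)silane | C=Cc1cccc(O[Si](C(C)C)(C(C)C)C(C)C)c1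
F3 | step 3 | (E)-triisopropyl{3-[14-(3-methoxyphenyl)tetradec-1-en-1-yl]phenoxy}silane | COc1cccc(CCCCCCCCCCCC/C=C/c2cccc(O[Si](C(C)C)(C(C)C)C(C)C)c2)c1
F4 | step 1 | 9-[3-(3-methoxyphenyl)propyl]-9-borabicyclo[3.3.1]nonane | COc1cccc(CCCB2C3CCCC2CCC3)c1
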